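A millimolar-hour of nucleophile is the unit we count in: while it runs, a steady feed lays down a known number of them, the charge times the time squared over twice the feed time.

| flask | electrophile | nucleophile | solid base | remark | time |
|---|---|---|---|---|---|
| eta | 20 mM | 27 mM (fed, over 15 h) | 6 mM | run made earlier |  |
| gamma | 20 mM | 60 mM (fed, over 15 h) | 6 mM | run made earlier |  |
| flask | 20 mM | 40.0 mM (fed, over 15 h) | 6.00 mM |  | 15 h |

| run | time / h | electrophile / % | target / % |
|---|---|---|---|
| eta | 1.00 | 99.7 | 0 |
| eta | 1.33 | 99.2 | 0.5 |
| eta | 2.00 | 99.4 | 0 |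
| eta | 3.00 | 99.5 | 2.4 |
| eta | 5.00 | 96.5 | 3.3 |
| eta | 8.00 | 91.7 | 9.7 |
| eta | 12.0 | 81.9 | 16.8 |
| gamma | 0.667 | 99.1 | 0 |
| gamma | 2.00 | 98.7 | 1.7 |
| gamma | 3.00 | 96.2 | 3.9 |
| gamma | 5.00 | 91.0 | 8.2 |
| gamma | 8.00 | 81.3 | 18.0 |
| gamma | 10.0 | 72.5 | 25.8 |
| gamma | 12.0 | 64.4 | 35.2 |

(readings scatter by 0.5 percentage points)

- part of the electrophile that has reacted at 15 h
- share of the unused nucleophile that is free and not bound as protonated nucleophile, at 15 h

By 12.0 h the gamma run had taken 288 mM·h and kept 64.4% of its electrophile. That puts the halving dose, the fed millimolar-hours in which the fraction of electrophile left halves, at 454 mM·h. The eta run, on a different charge, reads 450 mM·h at the same time.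

Our next flask gets 40.0 mM of nucleophile, and we leave the solid base at 6.00 mM. Its dose is 300 mM·h, so we expect 63.2% of the electrophile left and 36.8% reacted. The acid released then comes to 18.4% of the nucleophile charge, and the base to 15.0%. We reckon the free share at 77.5% if no base takes acid, and at 95.9% if all of it does; the earlier runs do not show how much nucleophile is bound, so we charge this flask to see it.

The forecast says 36% and 93%, the second “which is a guess”.

The flask gives 35.5% and 78.9%.

    electrophile + nucleophile → acid set free + target (k = 2.00 M⁻¹ h⁻¹)
    nucleophile + acid set free ⇌ protonated nucleophile, settled at all times (K = 2500 M⁻¹)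
    acid set free + free base ⇌ salt of the base, settled at all times (K = 88.0 M⁻¹)
    solid base ⇌ free base, rate k4*(cs4 - [free base]) while solid is left; crystals form when [free base] > cs4 (solubility = 17.0 mM, k = 0.0300 h⁻¹)
    electrophile → decomposition product (k = 1.30 × 10⁻⁵ h⁻¹)
    target ⇌ isomer of the product (K = 0.590, k = 0.0110 h⁻¹)

The flask's free share lies nearer our low end, with 6.93 mM of protonated nucleophile beside 0.0558 mM of salt of the base at 15 h. A neighbour flask with 100 mM of nucleophile has a dose that predicts 68.2% reacted, and it gave 68.4%. This flask is not at rest at 15 h. Counted on to 150 h with the whole charge kept, the dose would leave 0.0165% of the electrophile, yet 6.33% stands there, with 93.7% reacted. Meanwhile target goes from 33.4% to 60.7%, and isomer of the product from 2.01% to 32.9%.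

Readings and results are simulated on assumed constants; noise was put on by code.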